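## Retrosynthetic overview

1. The allyl group goes on last, by Suzuki–Miyaura allylation of the C6 bromide. Both benzene rings are bought, so the dioxane ring is the only ring made.
2. The dioxane ring is closed by O–C(aryl) bond formation, benzylic OH onto an ortho C–Br. No stereocentre is touched, so the threo alcohol becomes the trans ring.
3. The benzylic carbinol comes from catalyst-controlled transfer hydrogenation of an α-aryloxy ketone.
4. The C–OAr bond at the methyl-bearing carbon comes from Mitsunobu inversion of an (S)-α-hydroxy ketone with 2,4-dibromophenol. The para Br is the allyl handle and the ortho Br the ring-closure handle, which fixes the regiochemistry.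
5. The key C–C bond (ArC–CMe) joins two aldehyde carbonyl carbons in an enantioselective ThDP-enzyme cross-acyloin. Trimethoxybenzaldehyde serves as the aroyl anion (Breslow enaminol) and acetaldehyde as the acceptor.

Assumption: recombinant Pseudomonas putida benzoylformate decarboxylase (BFD) counts as an obtainable catalyst and takes 1 as donor aldehyde, as it does other meta- and para-methoxybenzaldehydes.

## Route

**Step 1**
Reactants: 1 3,4,5-trimethoxybenzaldehyde; 2 acetaldehyde
Product: 4 (S)-2-hydroxy-1-(3,4,5-trimethoxyphenyl)propan-1-one, via ThDP-bound Breslow enaminol 3 (not isolated)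
Conditions: BFD (P. putida, recombinant), ThDP (0.5 mM), MgSO4 (2.5 mM), KH2PO4/K2HPO4 buffer pH 7.0/DMSO 4:1, 2 (10 equiv, fed in portions), 25 °C, 48 h
Reagents that add atoms: none
Why: Enzymatic asymmetric cross-benzoin (acyloin) carboligation, in which the thiazolium ylide of ThDP adds to 1 and turns its carbonyl carbon into the nucleophilic carbon of Breslow enaminol 3 (an aroyl anion equivalent), which attacks the carbonyl carbon of 2 held in the small acceptor pocket of BFD so that only one face is open and the new carbinol centre is set as S, as known for benzaldehyde and its 3-methoxy, 4-methoxy and 3,5-dimethoxy congeners, while the excess of 2 and the poor acceptor quality of electron-rich 1 suppress the homo-benzoin.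

**Step 2**
Reactants: 4 (S)-2-hydroxy-1-(3,4,5-trimethoxyphenyl)propan-1-one; 5 2,4-dibromophenol
Product: 6 (R)-2-(2,4-dibromophenoxy)-1-(3,4,5-trimethoxyphenyl)propan-1-one
Conditions: PPh3 (1.3 equiv), DIAD (1.3 equiv), toluene, 0 °C to rt
Reagents that add atoms: none
Why: Mitsunobu reaction, in which the acidic phenol 5 (pKa about 8) displaces the activated secondary alcohol by an SN2 process that the neighbouring carbonyl accelerates, so the S carbinol is inverted to the R aryl ether and the near-neutral medium leaves the enolisable centre alone.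

**Step 3**
Reactants: 6 (R)-2-(2,4-dibromophenoxy)-1-(3,4,5-trimethoxyphenyl)propan-1-one
Product: 7 (1R,2R)-2-(2,4-dibromophenoxy)-1-(3,4,5-trimethoxyphenyl)propan-1-ol (threo)
Conditions: RuCl[(S,S)-TsDPEN](p-cymene) (1 mol %), HCO2H/Et3N 5:2, CH2Cl2, 0 °C to rt; minor erythro isomer removed by chromatography or crystallisation
Reagents that add atoms: none
Why: Noyori–Ikariya asymmetric transfer hydrogenation, in which the (S,S)-catalyst delivers hydride in the same spatial sense as for (S)-1-phenylethanol (here called 1R because CH(OAr)CH3 outranks aryl), the polar Felkin–Anh bias of the poorly chelating dibromophenoxy group points the same way (threo), the acidic medium does not epimerise C2, and aryl bromides are inert.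

**Step 4**
Reactants: 7 (1R,2R)-2-(2,4-dibromophenoxy)-1-(3,4,5-trimethoxyphenyl)propan-1-ol
Product: 8 (2R,3R)-6-bromo-2-methyl-3-(3,4,5-trimethoxyphenyl)-2,3-dihydro-1,4-benzodioxine (trans)
Conditions: CuI (10 mol %), 3,4,7,8-tetramethyl-1,10-phenanthroline (20 mol %), Cs2CO3 (1.5 equiv), toluene, 100 °C
Reagents that add atoms: none
Why: Intramolecular Ullmann-type C–O coupling, in which the copper alkoxide can reach only the ortho C–Br (six-membered ring) so the para C–Br stays, and because the new bond is O–C(aryl) both stereocentres are retained and threo 7 maps onto the trans ring with the remaining bromine para to the oxygen on the methyl-bearing carbon.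

**Step 5**
Reactants: 8 (2R,3R)-6-bromo-2-methyl-3-(3,4,5-trimethoxyphenyl)-2,3-dihydro-1,4-benzodioxine; 9 allylboronic acid pinacol ester
Product: 10 (2R,3R)-6-allyl-2-methyl-3-(3,4,5-trimethoxyphenyl)-2,3-dihydro-1,4-benzodioxine (target)
Conditions: Pd(PPh3)4 (5 mol %), CsF (3 equiv), 9 (1.5 equiv), THF, reflux
Reagents that add atoms: none
Why: Suzuki–Miyaura allylation, in which zerovalent palladium inserts into the aryl C–Br bond, fluoride-activated 9 transfers the allyl group, and the mild, weakly basic conditions touch no stereocentre and avoid allyl-to-propenyl isomerisation.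

## Compound list

1 | 3,4,5-trimethoxybenzaldehyde | COc1cc(C=O)cc(OC)c1OC | starting material
2 | acetaldehyde | CC=O | starting material
3 | ThDP-bound Breslow enaminol of 1 (enzyme-bound aroyl anion equivalent) | Cc1ncc(CN2C(=C(O)c3cc(OC)c(OC)c(OC)c3)SC(CCOP(=O)(O)OP(=O)(O)O)=C2C)c(N)n1 | intermediate
4 | (S)-2-hydroxy-1-(3,4,5-trimethoxyphenyl)propan-1-one | C[C@H](O)C(=O)c1cc(OC)c(OC)c(OC)c1 | intermediate
5 | 2,4-dibromophenol | Oc1ccc(Br)cc1Br | starting material
6 | (R)-2-(2,4-dibromophenoxy)-1-(3,4,5-trimethoxyphenyl)propan-1-one | C[C@@H](Oc1ccc(Br)cc1Br)C(=O)c1cc(OC)c(OC)c(OC)c1 | intermediate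
7 | (1R,2R)-2-(2,4-dibromophenoxy)-1-(3,4,5-trimethoxyphenyl)propan-1-ol | C[C@@H](Oc1ccc(Br)cc1Br)[C@H](O)c1cc(OC)c(OC)c(OC)c1 | intermediate
8 | (2R,3R)-6-bromo-2-methyl-3-(3,4,5-trimethoxyphenyl)-2,3-dihydro-1,4-benzodioxine | Brc1ccc2c(c1)O[C@H](c1cc(OC)c(OC)c(OC)c1)[C@@H](C)O2 | intermediate
9 | allylboronic acid pinacol ester (2-allyl-4,4,5,5-tetramethyl-1,3,2-dioxaborolane) | C=CCB1OC(C)(C)C(C)(C)O1 | starting material
10 | (2R,3R)-6-allyl-2-methyl-3-(3,4,5-trimethoxyphenyl)-2,3-dihydro-1,4-benzodioxine | C=CCc1ccc2c(c1)O[C@H](c1cc(OC)c(OC)c(OC)c1)[C@@H](C)O2 | target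

## Step count and risks

Total step count: 5. Longest linear sequence: 5 (1 → 4 → 6 → 7 → 8 → 10).

**Step 1 is the most likely to fail.**
- Risk: BFD may turn over the bulky trimethoxy donor slowly or with reduced ee.
- Fallback, from 1 back to 4: replace the catalytic acyl anion by a stoichiometric one and obtain the enantiomer by resolution.
- Propane-1,3-dithiol with BF3·OEt2 converts 1 into 2-(3,4,5-trimethoxyphenyl)-1,3-dithiane F1.
- Deprotonation with n-BuLi (THF, −40 °C) and addition to 2 gives racemic 1-[2-(3,4,5-trimethoxyphenyl)-1,3-dithian-2-yl]ethan-1-ol F2.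
- MeI/CaCO3 in aqueous MeCN unmasks racemic 2-hydroxy-1-(3,4,5-trimethoxyphenyl)propan-1-one F3.
- Candida antarctica lipase B with vinyl acetate acetylates the R enantiomer to (R)-1-oxo-1-(3,4,5-trimethoxyphenyl)propan-2-yl acetate F4. This leaves 4, which is separated by chromatography (at most 50 %).

**Step 4 is second.**
- Risk: at 100 °C the benzylic alkoxide could expel the good leaving group dibromophenoxide to give an epoxide. It could also shift the aryl group by a Smiles rearrangement, which would scramble regiochemistry and configuration.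

**Step 3 is third.**
- Risk: substrate bias could override the catalyst and favour the erythro alcohol, or C2 could epimerise.
- Fallback, from 6 back to 7: make the erythro alcohol on purpose and invert it.
- RuCl[(R,R)-TsDPEN](p-cymene) with HCO2H/Et3N (or Zn(BH4)2) gives (1S,2R)-2-(2,4-dibromophenoxy)-1-(3,4,5-trimethoxyphenyl)propan-1-ol F5.
- Mitsunobu esterification with 4-nitrobenzoic acid gives (1R,2R)-2-(2,4-dibromophenoxy)-1-(3,4,5-trimethoxyphenyl)propyl 4-nitrobenzoate F6.
- K2CO3/MeOH then releases 7.

## Further compounds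

F1 | step 1 | 2-(3,4,5-trimethoxyphenyl)-1,3-dithiane | COc1cc(C2SCCCS2)cc(OC)c1OC
F2 | step 1 | racemic 1-[2-(3,4,5-trimethoxyphenyl)-1,3-dithian-2-yl]ethan-1-ol | CC(O)C1(SCCCS1)c1cc(OC)c(OC)c(OC)c1
F3 | step 1 | racemic 2-hydroxy-1-(3,4,5-trimethoxyphenyl)propan-1-one | CC(O)C(=O)c1cc(OC)c(OC)c(OC)c1
F4 | step 1 | (R)-1-oxo-1-(3,4,5-trimethoxyphenyl)propan-2-yl acetate | C[C@@H](OC(C)=O)C(=O)c1cc(OC)c(OC)c(OC)c1
F5 | step 3 | (1S,2R)-2-(2,4-dibromophenoxy)-1-(3,4,5-trimethoxyphenyl)propan-1-ol | C[C@@H](Oc1ccc(Br)cc1Br)[C@@H](O)c1cc(OC)c(OC)c(OC)c1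
F6 | step 3 | (1R,2R)-2-(2,4-dibromophenoxy)-1-(3,4,5-trimethoxyphenyl)propyl 4-nitrobenzoate | C[C@@H](Oc1ccc(Br)cc1Br)[C@H](OC(=O)c1ccc(cc1)[N+](=O)[O-])c1cc(OC)c(OC)c(OC)c1
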